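The numbers in the tables are calculated from invented constants, and the scatter is random.

How slowly does Xa leave once it has passed its top? That is what the green run can tell us, so the examination starts there.

the same everywhere: Ze 0.264 M
- green: Qe 1.3 M; run made earlier
- flask: Qe 0.88 M; time 5.0 h
green run (percent of the Qe charged)

| time / min | Xa / % |
|---|---|
| 5.00 | 34.0 |
| 15.0 | 16.1 |
| 25.0 | 9.6 |
| 40.0 | 4.7 |
| 50.0 | 3.9 |
| 80.0 | 2.1 |
| 90.0 | 3.8 |

(standard deviation of a reading: 1 percentage point)
- the numbers in the tables scatter with a standard deviation of 1 percentage point
- a reading or a percentage of Xa counts all its forms, free or not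
- when, up to 5.0 h, the flask holds most Xa
- the amount of Xa, in percent of the Qe charged, at that time
- the first time at which Xa reaches 23%, in the same percent, in min

What do the readings show? A fall with no early rise: the first reading, 34.0% at 5.00 min, is already the highest.

Then put a number on the slowness. The fall constant, the pseudo-first-order rate at which Xa shrinks over the first span of the green run, is the logarithm of the ratio of the first two readings divided by the time between them: 0.0748 min⁻¹.

Does it hold later? Not far: it predicts 7.62% at 25.0 min, but the reading is 9.6%. I trust it over the early span.

And the other end? Run back to time zero, the line stands at 49.4%. Xa starts from nothing and I take its curve to join that line from below, so I put the green top between the first reading and that figure, before or near 5.00 min.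

The weak spot: this flask has less Qe. With Ze unchanged and no run at another Qe, I carry that bracket over as it stands. The readings hold no point on the rise, so I can say only that the asked level comes earlier than the top.

The forecast gives 0.05 h, 42% and 1 min, and says of itself: “This is weakly constrained.”

The flask tops at 3.99 min with 33.2%, 0.80 percentage points under my lower edge against a scatter of 1 point, and reaches the level at 1.35 min. From that top, the fall constant predicts 13.5% at 16 min, and the flask holds 13.8%.

    Qe + Ze → Wy (k = 0.234 L mol⁻¹ min⁻¹)
    Qe ⇌ Xa (K = 1.62, k = 0.259 min⁻¹)
    Qe + Xa ⇌ Ej, settled at all times (K = 3.70 L mol⁻¹)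
    Xa ⇌ Ve (k = 0.198 min⁻¹)
    Qe ⇌ Ve (K = 43.0, k = 0.0483 min⁻¹)

The neighbour flask charges 1.1 M of Ze. Taken at its charge, the added Ze gives free Qe an extra loss constant of 0.196 min⁻¹, larger than the carried 0.0748 min⁻¹. That constant acts on free Qe and the carried one on Xa with all its forms, so I draw no top from the pair. The neighbour's top stands at 25.8%.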